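**Strategy.** The route rests on cutting the C9–C10 bond of the cis-diol inside the seven-membered ring B. Both carbons are carbinol carbons, so the bond can arise from two aldehyde carbons by reductive coupling. One operation with samarium diiodide closes ring B onto the preformed cyclopentane (ring A) and sets the C9 and C10 hydroxyls cis. The precursor is a trans-1,2-disubstituted cyclopentane carrying a formyl group on the quaternary C1 and, on C5, a chain (C6 isovalerate, C7) ending in an α-alkoxy aldehyde (C9) whose quaternary C8 holds the later epoxide as a C8,C14 acetonide. It is assembled convergently by an aldol union of two enantioenriched fragments.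

Key step: step 13

Labels: C1 quaternary methyl carbon; C2, C3 ring CH2; C4 isopropyl carbinol; C5 ring-fusion CH; C6 ester carbinol; C7 CH2; C8 spiro carbon with C14 its CH2; C9, C10 diol carbons (C10 on C1). These daucane labels are used for all intermediates; PMB = 4-methoxybenzyl.
Assumption: the chiral sulfonate-bearing imidazolinium salt (NHC precursor) of step 1 is prepared by its known route and used as the enantiomer that gives (R)-5.

Step 1
Reactants: 1 3-methylcyclopent-2-en-1-one; 2 propyne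
Product: 5 triethyl{[(3R)-3-methyl-3-(2-methylprop-1-en-1-yl)cyclopent-1-en-1-yl]oxy}silane, via alkenylalane 3 (not isolated), via aluminium enolate 4 (not isolated)
Conditions: 2, Me3Al, Cp2ZrCl2 (cat.), ClCH2CH2Cl, 22 °C; then 1, CuCl2·2H2O (5 mol %), chiral sulfonate-bearing imidazolinium salt (5 mol %), THF, −30 → 22 °C; then Et3SiOTf, −78 → 0 °C
Reagents that add atoms: trimethylaluminium, C[Al](C)C; triethylsilyl trifluoromethanesulfonate, CC[Si](CC)(CC)OS(=O)(=O)C(F)(F)F
Why: Zirconium-catalysed methylalumination of the alkyne (Negishi carboalumination) gives alkenylalane 3, whose copper–NHC-catalysed enantioselective conjugate addition to the β-methyl enone creates the C1 quaternary centre (R, set by the chiral ligand) with transfer of the alkenyl group, and silyl triflate capture of aluminium enolate 4 fixes the C4=C5 enol regiochemistry; the 2-methylpropenyl group is a bulky latent C10 aldehyde.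

Step 2
Reactants: 6 2-methylidenepropane-1,3-diol
Product: 7 2-{[(4-methoxyphenyl)methoxy]methyl}prop-2-en-1-ol
Conditions: NaH (1 equiv), 4-methoxybenzyl chloride (1 equiv), Bu4NI (cat.), THF, 0 °C → rt, diol in excess
Reagents that add atoms: 4-methoxybenzyl chloride, COc1ccc(CCl)cc1
Why: Williamson etherification of the monoalkoxide, with excess diol keeping double alkylation low and leaving the allylic alcohol needed for the directed epoxidation.

Step 3
Reactants: 7 2-{[(4-methoxyphenyl)methoxy]methyl}prop-2-en-1-ol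
Product: 8 [(2R)-2-{[(4-methoxyphenyl)methoxy]methyl}oxiran-2-yl]methanol
Conditions: Ti(OiPr)4 (10 mol %), D-(−)-diethyl tartrate (12 mol %), t-BuOOH, 4 Å molecular sieves, CH2Cl2, −20 °C
Reagents that add atoms: tert-butyl hydroperoxide, CC(C)(C)OO
Why: Sharpless asymmetric epoxidation of a 2-substituted allylic alcohol, in which the titanium–D-tartrate complex delivers the peroxide oxygen to one enantiotopic alkene face and so sets C8 by reagent control.

Step 4
Reactants: 8 [(2R)-2-{[(4-methoxyphenyl)methoxy]methyl}oxiran-2-yl]methanol; 9 vinylmagnesium bromide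
Product: 10 (2S)-2-{[(4-methoxyphenyl)methoxy]methyl}pent-4-ene-1,2-diol
Conditions: 9 (3 equiv), CuI (10 mol %), THF, −40 → 0 °C
Reagents that add atoms: none
Why: Copper-catalysed Grignard opening of the 2,2-disubstituted epoxide by SN2 attack at its CH2 carbon (the future C7) leaves the C8–O bond untouched, so C8 is retained, and a Payne shift of this glycidol is degenerate and cannot erode it.

Step 5
Reactants: 10 (2S)-2-{[(4-methoxyphenyl)methoxy]methyl}pent-4-ene-1,2-diol
Product: 11 (4R)-4-{[(4-methoxyphenyl)methoxy]methyl}-2,2-dimethyl-4-(prop-2-en-1-yl)-1,3-dioxolane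
Conditions: Me2C(OMe)2, PPTS (cat.), CH2Cl2, rt
Reagents that add atoms: 2,2-dimethoxypropane, COC(C)(C)OC
Why: Acid-catalysed transacetalisation closes the five-membered dioxolane on the only 1,2-diol, masking the C8 oxygen and C14 and keeping C14 distinct from the PMB-protected C9 arm.

Step 6
Reactants: 11 (4R)-4-{[(4-methoxyphenyl)methoxy]methyl}-2,2-dimethyl-4-(prop-2-en-1-yl)-1,3-dioxolane
Product: 13 2-[(4R)-4-{[(4-methoxyphenyl)methoxy]methyl}-2,2-dimethyl-1,3-dioxolan-4-yl]acetaldehyde, via vicinal diol 12 (not isolated)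
Conditions: OsO4 (2 mol %), NaIO4 (4 equiv), 2,6-lutidine, 1,4-dioxane–H2O (3:1), rt
Reagents that add atoms: osmium tetroxide, O=[Os](=O)(=O)=O; sodium periodate, [Na+].[O-]I(=O)(=O)=O
Why: Lemieux–Johnson oxidation (osmylation to diol 12, then periodate glycol cleavage) unveils the C6 aldehyde without ozone, which would attack the electron-rich PMB ring.

Step 7
Reactants: 5 triethyl{[(3R)-3-methyl-3-(2-methylprop-1-en-1-yl)cyclopent-1-en-1-yl]oxy}silane; 13 2-[(4R)-4-{[(4-methoxyphenyl)methoxy]methyl}-2,2-dimethyl-1,3-dioxolan-4-yl]acetaldehyde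
Product: 17 (2S,3R)-2-{(1S)-1-hydroxy-2-[(4R)-4-{[(4-methoxyphenyl)methoxy]methyl}-2,2-dimethyl-1,3-dioxolan-4-yl]ethyl}-3-methyl-3-(2-methylprop-1-en-1-yl)cyclopentan-1-one, via lithium enolate 14 (not isolated), via boron enolate 15 (not isolated), via boron aldolate 16 (not isolated)
Conditions: 5, MeLi, THF, 0 °C; Bu2BOTf, −78 °C; 13, −78 → −40 °C; then pH 7 buffer, MeOH, H2O2, 0 °C
Reagents that add atoms: none
Why: Silicon–lithium then lithium–boron exchange gives the regiodefined boron enolate 15, whose ring-enforced E geometry leads through a Zimmerman–Traxler chair to the anti aldol (C6, S), while the aldehyde approaches C5 on the face opposite the bulky 2-methylpropenyl group, i.e. cis to the C1 methyl (C5, S); the remote C8 centre should have no significant influence.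

Step 8
Reactants: 17 (2S,3R)-2-{(1S)-1-hydroxy-2-[(4R)-4-{[(4-methoxyphenyl)methoxy]methyl}-2,2-dimethyl-1,3-dioxolan-4-yl]ethyl}-3-methyl-3-(2-methylprop-1-en-1-yl)cyclopentan-1-one; 18 isopropylmagnesium chloride
Product: 19 (1R,2S,3R)-2-{(1S)-1-hydroxy-2-[(4R)-4-{[(4-methoxyphenyl)methoxy]methyl}-2,2-dimethyl-1,3-dioxolan-4-yl]ethyl}-3-methyl-3-(2-methylprop-1-en-1-yl)-1-(propan-2-yl)cyclopentan-1-ol
Conditions: 18 (4 equiv), CeCl3 (anhydrous, 4 equiv), THF, −78 → −40 °C
Reagents that add atoms: none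
Why: Organocerium addition (Grignard reagent with anhydrous CeCl3) suppresses enolisation and β-hydride reduction at the hindered ketone, the cerium aldolate chelate and the C5 side chain block the β face, and isopropyl therefore enters trans to the side chain to give the C4 tertiary alcohol cis to it (C4, R).

Step 9
Reactants: 19 (1R,2S,3R)-2-{(1S)-1-hydroxy-2-[(4R)-4-{[(4-methoxyphenyl)methoxy]methyl}-2,2-dimethyl-1,3-dioxolan-4-yl]ethyl}-3-methyl-3-(2-methylprop-1-en-1-yl)-1-(propan-2-yl)cyclopentan-1-ol; 20 3-methylbutanoyl chloride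
Product: 21 (1S)-1-[(1S,2R,5R)-2-hydroxy-5-methyl-5-(2-methylprop-1-en-1-yl)-2-(propan-2-yl)cyclopentyl]-2-[(4R)-4-{[(4-methoxyphenyl)methoxy]methyl}-2,2-dimethyl-1,3-dioxolan-4-yl]ethyl 3-methylbutanoate
Conditions: 20 (1.5 equiv), pyridine, DMAP (cat.), CH2Cl2, 0 °C → rt
Reagents that add atoms: none
Why: DMAP-catalysed acylation (nucleophilic catalysis) esterifies the secondary C6 hydroxyl, the tertiary C4 hydroxyl being far less reactive.

Step 10
Reactants: 21 (1S)-1-[(1S,2R,5R)-2-hydroxy-5-methyl-5-(2-methylprop-1-en-1-yl)-2-(propan-2-yl)cyclopentyl]-2-[(4R)-4-{[(4-methoxyphenyl)methoxy]methyl}-2,2-dimethyl-1,3-dioxolan-4-yl]ethyl 3-methylbutanoate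
Product: 22 (1S)-2-[(4R)-4-(hydroxymethyl)-2,2-dimethyl-1,3-dioxolan-4-yl]-1-[(1S,2R,5R)-2-hydroxy-5-methyl-5-(2-methylprop-1-en-1-yl)-2-(propan-2-yl)cyclopentyl]ethyl 3-methylbutanoate
Conditions: DDQ, CH2Cl2–pH 7 buffer (10:1), 0 °C
Reagents that add atoms: none
Why: Oxidative PMB ether cleavage by DDQ (hydride abstraction to the oxocarbenium ion, then hydrolysis) frees the C9 alcohol under buffered conditions that spare the acetonide, ester and alkene.

Step 11
Reactants: 22 (1S)-2-[(4R)-4-(hydroxymethyl)-2,2-dimethyl-1,3-dioxolan-4-yl]-1-[(1S,2R,5R)-2-hydroxy-5-methyl-5-(2-methylprop-1-en-1-yl)-2-(propan-2-yl)cyclopentyl]ethyl 3-methylbutanoate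
Product: 23 (1S)-2-[(4S)-4-formyl-2,2-dimethyl-1,3-dioxolan-4-yl]-1-[(1S,2R,5R)-2-hydroxy-5-methyl-5-(2-methylprop-1-en-1-yl)-2-(propan-2-yl)cyclopentyl]ethyl 3-methylbutanoate
Conditions: Dess–Martin periodinane, NaHCO3, CH2Cl2, 0 °C → rt
Reagents that add atoms: none
Why: Dess–Martin oxidation converts the neopentyl-type primary alcohol into the non-enolisable C9 aldehyde and does not touch the tertiary alcohol.

Step 12
Reactants: 23 (1S)-2-[(4S)-4-formyl-2,2-dimethyl-1,3-dioxolan-4-yl]-1-[(1S,2R,5R)-2-hydroxy-5-methyl-5-(2-methylprop-1-en-1-yl)-2-(propan-2-yl)cyclopentyl]ethyl 3-methylbutanoate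
Product: 25 (1S)-2-[(4S)-4-formyl-2,2-dimethyl-1,3-dioxolan-4-yl]-1-[(1S,2S,5R)-2-formyl-5-hydroxy-2-methyl-5-(propan-2-yl)cyclopentyl]ethyl 3-methylbutanoate, via ozonide 24 (not isolated)
Conditions: O3, CH2Cl2, −78 °C; then PPh3, −78 °C → rt
Reagents that add atoms: ozone, [O-][O+]=O
Why: Ozonolysis (1,3-dipolar cycloaddition, cycloreversion and recombination to ozonide 24, then reductive work-up) cleaves the only C=C bond to the C10 aldehyde, which like C9 is non-enolisable and cannot form a lactol because the C4 hydroxyl is trans to it.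

Step 13
Reactants: 25 (1S)-2-[(4S)-4-formyl-2,2-dimethyl-1,3-dioxolan-4-yl]-1-[(1S,2S,5R)-2-formyl-5-hydroxy-2-methyl-5-(propan-2-yl)cyclopentyl]ethyl 3-methylbutanoate
Product: 26 (1S,4R,5S,6S,8S,9S,10S)-4,9,10-trihydroxy-8,14-(propane-2,2-diyldioxy)daucan-6-yl 3-methylbutanoate
Conditions: SmI2 (3 equiv), t-BuOH (2 equiv), THF (0.01 M), −78 → −20 °C
Reagents that add atoms: none
Why: Single-electron transfer from divalent samarium converts the aldehydes into ketyls (or one ketyl that adds to the second, samarium-bound carbonyl), and C9–C10 forms inside an array in which trivalent samarium bridges both oxygens; the closest known reaction type is the SmI2-mediated intramolecular pinacol coupling of α-oxygenated dialdehydes to cyclic cis-1,2-diols, seven-membered rings included. Ring B closes in a 7-exo-trig mode, the carbon radical attacking the carbonyl carbon while its oxygen stays outside the new ring, and the trans arms on ring A make the product a trans-fused hydroazulene. At C9 and C10 the cis relation is enforced by the samarium bridge, and the face should be set by placing the bulky O–Sm units anti to the C1 methyl and anti to the C14 methylene of the spiro-dioxolane, i.e. on the α face, where the C8 dioxolane oxygen can join the chelate. The step needs cyclisation to beat intermolecular coupling and simple reduction (high dilution, tert-butanol as mild proton source, termini held close by ring A) and to beat reductive C8–O cleavage of the α-alkoxy ketyl (low temperature, no HMPA). Both aldehydes are non-enolisable, and the ester and acetal are inert to SmI2.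

Step 14
Reactants: 26 (1S,4R,5S,6S,8S,9S,10S)-4,9,10-trihydroxy-8,14-(propane-2,2-diyldioxy)daucan-6-yl 3-methylbutanoate
Product: 27 (1S,4R,5S,6S,8S,9S,10S)-4,8,9,10,14-pentahydroxydaucan-6-yl 3-methylbutanoate
Conditions: AcOH–H2O–THF (3:1:1), 40 °C
Reagents that add atoms: none
Why: Acid-catalysed acetal hydrolysis releases the C8,C14 diol as acetone is lost, under conditions mild enough for the ester and the tertiary alcohols.

Step 15
Reactants: 27 (1S,4R,5S,6S,8S,9S,10S)-4,8,9,10,14-pentahydroxydaucan-6-yl 3-methylbutanoate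
Product: 29 (1S,4R,5S,6S,8S,9S,10S)-8,14-epoxy-4,9,10-trihydroxydaucan-6-yl 3-methylbutanoate (CNP0307265.1), via primary tosylate 28 (not isolated)
Conditions: TsCl (1.1 equiv), Bu2SnO (5 mol %), Et3N, CH2Cl2, 0 °C → rt; then DBU, rt
Reagents that add atoms: none
Why: Tin-catalysed regioselective sulfonylation (stannylene acetal activation) tosylates only the primary C14 hydroxyl of the terminal 1,2-diol, and DBU then promotes intramolecular Williamson closure (3-exo-tet) by the C8 oxygen with C8 unchanged; the C9 hydroxyl is syn to the C8 oxygen and cannot reach the backside of C8, so no Payne rearrangement is expected.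

**Compound list**

1 | 3-methylcyclopent-2-en-1-one | CC1=CC(=O)CC1 | starting material
2 | propyne | CC#C | starting material
3 | dimethyl(2-methylprop-1-en-1-yl)alumane (formed in situ) | CC(C)=C[Al](C)C | intermediate
4 | {[(3R)-3-methyl-3-(2-methylprop-1-en-1-yl)cyclopent-1-en-1-yl]oxy}dimethylalumane (formed in situ) | C[Al](C)OC1=C[C@@](C)(C=C(C)C)CC1 | intermediate
5 | triethyl{[(3R)-3-methyl-3-(2-methylprop-1-en-1-yl)cyclopent-1-en-1-yl]oxy}silane | CC[Si](CC)(CC)OC1=C[C@@](C)(C=C(C)C)CC1 | intermediate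
6 | 2-methylidenepropane-1,3-diol | C=C(CO)CO | starting material
7 | 2-{[(4-methoxyphenyl)methoxy]methyl}prop-2-en-1-ol | COc1ccc(COCC(=C)CO)cc1 | intermediate
8 | [(2R)-2-{[(4-methoxyphenyl)methoxy]methyl}oxiran-2-yl]methanol | COc1ccc(COC[C@@]2(CO)CO2)cc1 | intermediate
9 | vinylmagnesium bromide | C=C[Mg]Br | starting material
10 | (2S)-2-{[(4-methoxyphenyl)methoxy]methyl}pent-4-ene-1,2-diol | COc1ccc(COC[C@@](O)(CO)CC=C)cc1 | intermediate
11 | (4R)-4-{[(4-methoxyphenyl)methoxy]methyl}-2,2-dimethyl-4-(prop-2-en-1-yl)-1,3-dioxolane | COc1ccc(COC[C@@]2(COC(C)(C)O2)CC=C)cc1 | intermediate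
12 | 3-[(4R)-4-{[(4-methoxyphenyl)methoxy]methyl}-2,2-dimethyl-1,3-dioxolan-4-yl]propane-1,2-diol (both C2 epimers, formed in situ) | COc1ccc(COC[C@@]2(COC(C)(C)O2)CC(O)CO)cc1 | intermediate
13 | 2-[(4R)-4-{[(4-methoxyphenyl)methoxy]methyl}-2,2-dimethyl-1,3-dioxolan-4-yl]acetaldehyde | COc1ccc(COC[C@@]2(COC(C)(C)O2)CC=O)cc1 | intermediate
14 | lithium (3R)-3-methyl-3-(2-methylprop-1-en-1-yl)cyclopent-1-en-1-olate (formed in situ) | [Li]OC1=C[C@@](C)(C=C(C)C)CC1 | intermediate
15 | dibutyl{[(3R)-3-methyl-3-(2-methylprop-1-en-1-yl)cyclopent-1-en-1-yl]oxy}borane (formed in situ) | CCCCB(CCCC)OC1=C[C@@](C)(C=C(C)C)CC1 | intermediate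
16 | C6 O-dibutylboryl aldolate of 17 (formed in situ) | COc1ccc(COC[C@@]3(COC(C)(C)O3)C[C@H](OB(CCCC)CCCC)[C@H]2C(=O)CC[C@]2(C)C=C(C)C)cc1 | intermediate
17 | (2S,3R)-2-{(1S)-1-hydroxy-2-[(4R)-4-{[(4-methoxyphenyl)methoxy]methyl}-2,2-dimethyl-1,3-dioxolan-4-yl]ethyl}-3-methyl-3-(2-methylprop-1-en-1-yl)cyclopentan-1-one | COc1ccc(COC[C@@]3(COC(C)(C)O3)C[C@H](O)[C@H]2C(=O)CC[C@]2(C)C=C(C)C)cc1 | intermediate
18 | isopropylmagnesium chloride | CC(C)[Mg]Cl | starting material
19 | (1R,2S,3R)-2-{(1S)-1-hydroxy-2-[(4R)-4-{[(4-methoxyphenyl)methoxy]methyl}-2,2-dimethyl-1,3-dioxolan-4-yl]ethyl}-3-methyl-3-(2-methylprop-1-en-1-yl)-1-(propan-2-yl)cyclopentan-1-ol | COc1ccc(COC[C@@]3(COC(C)(C)O3)C[C@H](O)[C@H]2[C@](O)(C(C)C)CC[C@]2(C)C=C(C)C)cc1 | intermediate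
20 | 3-methylbutanoyl chloride (isovaleryl chloride) | CC(C)CC(=O)Cl | starting material
21 | (1S)-1-[(1S,2R,5R)-2-hydroxy-5-methyl-5-(2-methylprop-1-en-1-yl)-2-(propan-2-yl)cyclopentyl]-2-[(4R)-4-{[(4-methoxyphenyl)methoxy]methyl}-2,2-dimethyl-1,3-dioxolan-4-yl]ethyl 3-methylbutanoate | COc1ccc(COC[C@@]3(COC(C)(C)O3)C[C@H](OC(=O)CC(C)C)[C@H]2[C@](O)(C(C)C)CC[C@]2(C)C=C(C)C)cc1 | intermediate
22 | (1S)-2-[(4R)-4-(hydroxymethyl)-2,2-dimethyl-1,3-dioxolan-4-yl]-1-[(1S,2R,5R)-2-hydroxy-5-methyl-5-(2-methylprop-1-en-1-yl)-2-(propan-2-yl)cyclopentyl]ethyl 3-methylbutanoate | OC[C@@]3(COC(C)(C)O3)C[C@H](OC(=O)CC(C)C)[C@H]2[C@](O)(C(C)C)CC[C@]2(C)C=C(C)C | intermediate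
23 | (1S)-2-[(4S)-4-formyl-2,2-dimethyl-1,3-dioxolan-4-yl]-1-[(1S,2R,5R)-2-hydroxy-5-methyl-5-(2-methylprop-1-en-1-yl)-2-(propan-2-yl)cyclopentyl]ethyl 3-methylbutanoate | O=C[C@@]3(COC(C)(C)O3)C[C@H](OC(=O)CC(C)C)[C@H]2[C@](O)(C(C)C)CC[C@]2(C)C=C(C)C | intermediate
24 | secondary ozonide of 23 (5,5-dimethyl-1,2,4-trioxolan-3-yl group at C1, formed in situ) | O=C[C@@]3(COC(C)(C)O3)C[C@H](OC(=O)CC(C)C)[C@H]2[C@](O)(C(C)C)CC[C@]2(C)C4OOC(C)(C)O4 | intermediate
25 | (1S)-2-[(4S)-4-formyl-2,2-dimethyl-1,3-dioxolan-4-yl]-1-[(1S,2S,5R)-2-formyl-5-hydroxy-2-methyl-5-(propan-2-yl)cyclopentyl]ethyl 3-methylbutanoate (C9,C10-dialdehyde) | O=C[C@@]1(COC(C)(C)O1)C[C@H](OC(=O)CC(C)C)[C@H]2[C@](O)(C(C)C)CC[C@]2(C)C=O | intermediate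
26 | (1S,4R,5S,6S,8S,9S,10S)-4,9,10-trihydroxy-8,14-(propane-2,2-diyldioxy)daucan-6-yl 3-methylbutanoate | CC(C)CC(=O)O[C@H]1C[C@]4(COC(C)(C)O4)[C@@H](O)[C@@H](O)[C@@]2(C)CC[C@@](O)(C(C)C)[C@H]12 | intermediate
27 | (1S,4R,5S,6S,8S,9S,10S)-4,8,9,10,14-pentahydroxydaucan-6-yl 3-methylbutanoate | CC(C)CC(=O)O[C@H]1C[C@](O)(CO)[C@@H](O)[C@@H](O)[C@@]2(C)CC[C@@](O)(C(C)C)[C@H]12 | intermediate
28 | 14-O-(4-methylbenzenesulfonyl) derivative of 27 (formed in situ) | CC(C)CC(=O)O[C@H]1C[C@](O)(COS(=O)(=O)c3ccc(C)cc3)[C@@H](O)[C@@H](O)[C@@]2(C)CC[C@@](O)(C(C)C)[C@H]12 | intermediate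
29 | (1S,4R,5S,6S,8S,9S,10S)-8,14-epoxy-4,9,10-trihydroxydaucan-6-yl 3-methylbutanoate (CNP0307265.1) | CC(C)CC(=O)O[C@H]1C[C@]2(CO2)[C@@H](O)[C@@H](O)[C@@]2(C)CC[C@@](O)(C(C)C)[C@H]12 | target

**Totals.** Total step count: 15. Longest linear sequence: 14 steps (steps 2–6, then 7–15, from 6).

**Steps most likely to fail**

Step 13 (pinacol closure). What may go wrong: reduction of the aldehydes without C–C bond formation, reductive loss of the C8 oxygen from the α-alkoxy ketyl, or delivery of the cis-diol on the β face. The fallback separates ring closure from diol installation. It sets out from 23. Wittig methylenation of the C9 aldehyde (Ph3P=CH2, THF, −78 → 0 °C) gives diene F1. Ring-closing metathesis with the second-generation Grubbs catalyst (toluene, 80 °C) joins the C8 vinyl and C1 2-methylpropenyl groups, with loss of 2-methylpropene, to give cycloheptene F2. Osmylation (OsO4 cat., N-methylmorpholine N-oxide, acetone–H2O) should add both hydroxyls suprafacially from the face opposite the C1 methyl and the C14 methylene. The fallback comes back to the route at 26.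

Step 7 (aldol union). What may go wrong: erosion of the chair-controlled anti preference through boat or open transition states at the congested enolate carbon, so that the C6 epimer forms in quantity. The fallback fixes C6 by inversion instead of by the aldol transition state. It sets out from 5 and 13: the C6-epimeric syn aldol F3 that then accompanies 17 is separated and carried through the organocerium addition of step 8 to the epimeric diol F4. Mitsunobu esterification of F4 with 3-methylbutanoic acid (PPh3, DIAD, toluene, acid in excess) should install the ester with inversion at C6. The fallback comes back to the route at 21.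

Step 8 (isopropyl addition). What may go wrong: retro-aldol cleavage of the metal aldolate, enolisation, or β-hydride reduction in place of addition at the hindered ketone. The fallback is a protecting-group detour that removes the free aldolate. It sets out from 17. Silylation (Et3SiOTf, 2,6-lutidine, CH2Cl2, −78 °C) gives the silyl ether F5. Addition of 18 with CeCl3 (THF, −78 → 0 °C) gives the tertiary alcohol F6, isopropyl again entering trans to the side chain. Desilylation (Bu4NF, THF, 0 °C) comes back to the route at 19.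

**Further compounds**

F1 | step 13 | (1S)-2-[(4R)-4-ethenyl-2,2-dimethyl-1,3-dioxolan-4-yl]-1-[(1S,2R,5R)-2-hydroxy-5-methyl-5-(2-methylprop-1-en-1-yl)-2-(propan-2-yl)cyclopentyl]ethyl 3-methylbutanoate | C=C[C@@]3(COC(C)(C)O3)C[C@H](OC(=O)CC(C)C)[C@H]2[C@](O)(C(C)C)CC[C@]2(C)C=C(C)C
F2 | step 13 | (1R,4R,5S,6S,8R)-4-hydroxy-8,14-(propane-2,2-diyldioxy)dauc-9-en-6-yl 3-methylbutanoate | CC(C)CC(=O)O[C@H]1C[C@]4(COC(C)(C)O4)C=C[C@@]2(C)CC[C@@](O)(C(C)C)[C@H]12
F3 | step 7 | (2S,3R)-2-{(1R)-1-hydroxy-2-[(4R)-4-{[(4-methoxyphenyl)methoxy]methyl}-2,2-dimethyl-1,3-dioxolan-4-yl]ethyl}-3-methyl-3-(2-methylprop-1-en-1-yl)cyclopentan-1-one | COc1ccc(COC[C@@]3(COC(C)(C)O3)C[C@@H](O)[C@H]2C(=O)CC[C@]2(C)C=C(C)C)cc1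
F4 | step 7 | (1R,2S,3R)-2-{(1R)-1-hydroxy-2-[(4R)-4-{[(4-methoxyphenyl)methoxy]methyl}-2,2-dimethyl-1,3-dioxolan-4-yl]ethyl}-3-methyl-3-(2-methylprop-1-en-1-yl)-1-(propan-2-yl)cyclopentan-1-ol | COc1ccc(COC[C@@]3(COC(C)(C)O3)C[C@@H](O)[C@H]2[C@](O)(C(C)C)CC[C@]2(C)C=C(C)C)cc1
F5 | step 8 | (2S,3R)-2-{(1S)-2-[(4R)-4-{[(4-methoxyphenyl)methoxy]methyl}-2,2-dimethyl-1,3-dioxolan-4-yl]-1-[(triethylsilyl)oxy]ethyl}-3-methyl-3-(2-methylprop-1-en-1-yl)cyclopentan-1-one | COc1ccc(COC[C@@]3(COC(C)(C)O3)C[C@H](O[Si](CC)(CC)CC)[C@H]2C(=O)CC[C@]2(C)C=C(C)C)cc1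
F6 | step 8 | (1R,2S,3R)-2-{(1S)-2-[(4R)-4-{[(4-methoxyphenyl)methoxy]methyl}-2,2-dimethyl-1,3-dioxolan-4-yl]-1-[(triethylsilyl)oxy]ethyl}-3-methyl-3-(2-methylprop-1-en-1-yl)-1-(propan-2-yl)cyclopentan-1-ol | COc1ccc(COC[C@@]3(COC(C)(C)O3)C[C@H](O[Si](CC)(CC)CC)[C@H]2[C@](O)(C(C)C)CC[C@]2(C)C=C(C)C)cc1
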